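The leftover in elm, once its readings went flat, was 45.0% of the starting material charged, present as something other than target, so I reckoned with that leftover and not with the target.

| flask | starting material | gas phase | free catalyst | impurity | temperature | remark | time |
|---|---|---|---|---|---|---|---|
| elm | 0.20 M | 7.9 mM (held) | 10 mM | 7.9 mM | 35 °C | the very flask that is asked about, followed so far |  |
| cedar | 0.20 M | 7.9 mM (held) | 10 mM | 7.9 mM | 41 °C | run made earlier |  |
| flask | 0.20 M | 7.9 mM (held) | 10 mM | 7.9 mM | 35 °C |  | 2.0 d |

| run | time / h | target / % |
|---|---|---|
| elm | 6.00 | 48.5 |
| elm | 12.0 | 54.4 |
| elm | 20.0 | 54.8 |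
| elm | 25.0 | 54.9 |
| elm | 30.0 | 55.1 |
| elm | 40.0 | 55.1 |
| cedar | 6.00 | 64.7 |
| cedar | 12.0 | 68.9 |
| cedar | 20.0 | 69.3 |
| cedar | 25.0 | 68.4 |
| cedar | 30.0 | 67.2 |
| cedar | 40.0 | 67.9 |

(each reading ± 0.5 percentage points)

- teal: at 2.0 d raise the temperature by 20 K, then wait 15 h
- ochre: at 2.0 d add free catalyst, 100% of the amount charged, then wait 15 h
- blue: change nothing and wait 15 h more
- green: at 2.0 d take out 90% of the target then present, then wait 15 h

- target, in percent of the starting material first charged, at 2.0 d
- the remedy with the largest gain of target, or "none" below 2 percentage points (teal / ochre / blue / green / none)
- target present, with what was taken out counted in, in percent of the starting material first charged, after teal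
- target present, with what was taken out counted in, in percent of the starting material first charged, after green

- target that was removed still counts
- at the start none of the gas phase is in solution
- additions bring no volume worth counting

Had elm stopped by 2.0 d? Its plateau, the mean of the readings from 20.0 h on, was 55.0%. The gap to that plateau fell from 6.5 percentage points at 6.00 h to 0.58 points at 12.0 h, which is less, against a scatter of 0.5 points. The asked time lay much later than that, so I answered 55.0% for now.

What could move the plateau? Elm held 0.819 parts of other material per part of target, and I called this non-target over target at the plateau the leftover ratio. Cedar, with plateau 68.2%, gave 0.466, so going from 35 °C to 41 °C divided the ratio by 1.76. The runs did not tell me what the leftover was, but I committed to material in exchange with target, that is, thermodynamic control. I therefore put ochre and blue at no gain.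

What did the other two remedies give? For teal I let the ratio fall by the same factor for each equal temperature step, which gave 0.125 and a target of 88.9%. For green I worked with the fraction left: 50.5% of the charge stayed in the flask and split as before, so the non-target part was that share times 45.0%, and the target counted 77.3%. Teal therefore ranked above green.

The forecast said 55%, teal, 88% after teal, a little below my figure, and 77% after green, while granting that “catalyst death would fit the curves about equally well”.

The flask gave 54.9% at 2.0 d, teal as best, 88.6% after teal and 77.2% after green. The gains were 34 points for teal, 22 points for green, 0 points for ochre and 0 points for blue.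

    gas phase ⇌ dissolved gas, rate k1*(csat - [dissolved gas]) (kL = 0.245 s⁻¹)
    starting material + dissolved gas + free catalyst → free catalyst + target (k = 6.09 M⁻² s⁻¹, Ea = 36.0 kJ mol⁻¹)
    target ⇌ isomer of the product (K = 0.820, k = 0.00237 s⁻¹, Ea = 83.0 kJ mol⁻¹, ΔH = −78.0 kJ mol⁻¹)
    free catalyst + impurity → spent catalyst (k = 2.29 M⁻¹ s⁻¹, Ea = 45.0 kJ mol⁻¹)
    (constants at 35 °C)

At 48.0 h the flask held 54.9% target, 45.1% isomer of the product and 0% starting material, so the leftover ratio I had read as 0.819 stood for isomer of the product over target. The forward half-life of target turning into isomer of the product, 0.081 h, was far shorter than 2.0 d. Carried to a repeat of this flask at 60 °C, the ratio became 0.0783, which meant 92.7% target. That neighbour held 92.3% target and 7.71% isomer of the product.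

The runs were computed with constants of no real substance; noise was put on by code.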